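The route rests on cutting the C4–C5 bond (germacrane numbering), which is both an edge of the ten-membered carbocycle and the C–C bond of the 4,5-oxirane. In the precursor these two carbons are bridged only by a sulfonyl group, in an eleven-membered thiacycle that already holds C6, C7, C8 and the E C1=C10 olefin. A Ramberg–Bäcklund reaction joins C4 to C5, contracts the thiacycle to the germacrane ring and leaves the E C4=C5 olefin; it exploits the C6 oxygen next to C5 (carried as an inert alkoxide) and erases the C4 stereocentre, so both sulfone epimers converge. Oxygen then replaces sulfur: peracid epoxidation of both ring olefins gives the diepoxide.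

Key step: step 16

Remarks on the chemistry:
- Germacrane numbering is used for all intermediates: C1–C10 ring, C11–C13 lactone carbons, C14 on C10, C15 on C4. Compounds 1, 4, 10 and 11 are commercial.
- The sulfur-bearing carbon C4 is carried as a 1:1 epimer mixture from 7 to 24 and is left undefined in the SMILES.
- Assumption: the zinc allylation of step 10 follows the closed chair transition state and gives the 8S adduct 16. If the 8R adduct 18 forms directly, step 11 is omitted.

Step 1
Reactants: 1 tert-butyl(but-3-yn-1-yloxy)dimethylsilane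
Product: 3 tert-butyl{[(3E)-4-iodo-3-methylbut-3-en-1-yl]oxy}dimethylsilane, via alkenylalane 2 (not isolated)
Conditions: Me3Al, Cp2ZrCl2 (cat.), CH2Cl2, 0 °C to rt; then I2, THF, −30 °C
Reagents that add atoms: trimethylaluminium C[Al](C)C; iodine II
Why: Zirconium-catalysed syn-carboalumination (Negishi) puts the methyl group on the internal and aluminium on the terminal alkyne carbon, and iodinolysis with retention should give the E-iodoalkene that later becomes the E C1=C10 olefin.

Step 2
Reactants: 3 tert-butyl{[(3E)-4-iodo-3-methylbut-3-en-1-yl]oxy}dimethylsilane; 4 (±)-but-3-en-2-ol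
Product: 6 (±)-(5E)-8-(tert-butyldimethylsilyloxy)-6-methyloct-5-en-2-ol, via alkylborane 5 (not isolated)
Conditions: 9-BBN-H (2.2 equiv), THF, rt; then 3, PdCl2(dppf) (5 mol%), AsPh3, Cs2CO3, DMF/H2O, rt
Reagents that add atoms: none
Why: Anti-Markovnikov hydroboration of 4 (one equivalent of borane is used up by the hydroxyl) and B-alkyl Suzuki–Miyaura coupling with 3 should join C1 to C2 with retention of the olefin geometry.

Step 3
Reactants: 6 (±)-(5E)-8-(tert-butyldimethylsilyloxy)-6-methyloct-5-en-2-ol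
Product: 7 (±)-S-[(5E)-8-(tert-butyldimethylsilyloxy)-6-methyloct-5-en-2-yl] ethanethioate
Conditions: AcSH, PPh3, DIAD, THF, 0 °C
Reagents that add atoms: thioacetic acid CC(=O)S
Why: The Mitsunobu reaction with thioacetic acid converts the secondary alcohol into the thioester with inversion, and since C4 is racemic and later becomes sp2 its configuration is of no consequence.

Step 4
Reactants: 7 (±)-S-[(5E)-8-(tert-butyldimethylsilyloxy)-6-methyloct-5-en-2-yl] ethanethioate
Product: 8 (±)-S-[(5E)-8-hydroxy-6-methyloct-5-en-2-yl] ethanethioate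
Conditions: HF·pyridine, pyridine, THF, 0 °C to rt
Reagents that add atoms: none
Why: HF·pyridine cleaves the primary silyl ether and leaves the thioester intact.

Step 5
Reactants: 8 (±)-S-[(5E)-8-hydroxy-6-methyloct-5-en-2-yl] ethanethioate
Product: 9 (±)-S-[(5E)-6-methyl-8-oxooct-5-en-2-yl] ethanethioate
Conditions: Dess–Martin periodinane, NaHCO3, CH2Cl2, 0 °C; used crude
Reagents that add atoms: none
Why: Buffered Dess–Martin oxidation should give the β,γ-unsaturated aldehyde without moving the olefin into conjugation.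

Step 6
Reactants: 10 (4R)-2,2-dimethyl-1,3-dioxolane-4-carbaldehyde; 11 methyl acrylate
Product: 12 methyl 2-{[(4R)-2,2-dimethyl-1,3-dioxolan-4-yl](hydroxy)methyl}prop-2-enoate (both carbinol epimers)
Conditions: DABCO (0.5 equiv), dioxane/H2O, rt, 3–5 d
Reagents that add atoms: none
Why: The Morita–Baylis–Hillman reaction forms the C7–C11 bond, the new carbinol centre arises as a mixture that step 9 erases, and C6 comes from the chiral pool.

Step 7
Reactants: 12 methyl 2-{[(4R)-2,2-dimethyl-1,3-dioxolan-4-yl](hydroxy)methyl}prop-2-enoate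
Product: 13 (5R)-4-hydroxy-5-(hydroxymethyl)-3-methylideneoxolan-2-one (both C4 epimers)
Conditions: TFA/H2O (9:1), 0 °C to rt; then toluene azeotrope
Reagents that add atoms: none
Why: Aqueous acid removes the acetonide and the C6 hydroxyl closes onto the ester (5-exo-trig lactonisation), which should be favoured over six-ring closure by the primary hydroxyl.

Step 8
Reactants: 13 (5R)-4-hydroxy-5-(hydroxymethyl)-3-methylideneoxolan-2-one
Product: 14 [(2R)-3-hydroxy-4-methylidene-5-oxooxolan-2-yl]methyl 4-methylbenzenesulfonate (both C3 epimers)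
Conditions: TsCl (1.05 equiv), pyridine, CH2Cl2, −10 °C
Reagents that add atoms: p-toluenesulfonyl chloride Cc1ccc(cc1)S(Cl)(=O)=O
Why: The primary hydroxyl should be sulfonylated selectively over the more hindered secondary allylic one.

Step 9
Reactants: 14 [(2R)-3-hydroxy-4-methylidene-5-oxooxolan-2-yl]methyl 4-methylbenzenesulfonate
Product: 15 [(2S)-4-(bromomethyl)-5-oxo-2,5-dihydrofuran-2-yl]methyl 4-methylbenzenesulfonate
Conditions: PBr3, Et2O, 0 °C
Reagents that add atoms: phosphorus tribromide BrP(Br)Br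
Why: SN2′ bromination of the Baylis–Hillman-type allylic alcohol shifts the olefin into the ring (C7=C11), erasing the carbinol centre and giving the 3-(bromomethyl)butenolide with C6 untouched.

Step 10
Reactants: 9 (±)-S-[(5E)-6-methyl-8-oxooct-5-en-2-yl] ethanethioate; 15 [(2S)-4-(bromomethyl)-5-oxo-2,5-dihydrofuran-2-yl]methyl 4-methylbenzenesulfonate
Product: 16 S-[(5E,8S)-8-hydroxy-6-methyl-8-{(2S,3R)-4-methylidene-5-oxo-2-[(tosyloxy)methyl]oxolan-3-yl}oct-5-en-2-yl] ethanethioate
Conditions: Zn dust, THF/sat. aq. NH4Cl, 0 °C to rt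
Reagents that add atoms: none
Why: Barbier allylation through the γ-carbon C7 of the allylzinc should occur anti to the C6 substituent (trans C6/C7) and, through a closed chair transition state with the ring-locked E-type allyl unit and an equatorial aldehyde residue, give the 7,8-anti adduct (8S) while the lactone olefin moves to the exocyclic position.

Step 11
Reactants: 16 S-[(5E,8S)-8-hydroxy-6-methyl-8-{(2S,3R)-4-methylidene-5-oxo-2-[(tosyloxy)methyl]oxolan-3-yl}oct-5-en-2-yl] ethanethioate
Product: 18 S-[(5E,8R)-8-hydroxy-6-methyl-8-{(2S,3R)-4-methylidene-5-oxo-2-[(tosyloxy)methyl]oxolan-3-yl}oct-5-en-2-yl] ethanethioate, via formate 17 (not isolated)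
Conditions: HCO2H, PPh3, DIAD, THF, 0 °C; then KHCO3, MeOH, 0 °C
Reagents that add atoms: formic acid OC=O
Why: Mitsunobu inversion with formic acid (SN2 at C8) sets the required 8R (8β) configuration, and the labile formate is methanolysed under conditions that should spare thioester, sulfonate and lactone.

Step 12
Reactants: 18 S-[(5E,8R)-8-hydroxy-6-methyl-8-{(2S,3R)-4-methylidene-5-oxo-2-[(tosyloxy)methyl]oxolan-3-yl}oct-5-en-2-yl] ethanethioate
Product: 19 S-[(5E,8R)-6-methyl-8-{(2S,3S)-4-methylidene-5-oxo-2-[(tosyloxy)methyl]oxolan-3-yl}-8-(triisopropylsilyloxy)oct-5-en-2-yl] ethanethioate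
Conditions: TIPSOTf, 2,6-lutidine, CH2Cl2, 0 °C
Reagents that add atoms: triisopropylsilyl triflate CC(C)[Si](OS(=O)(=O)C(F)(F)F)(C(C)C)C(C)C
Why: Silylation blocks O8 with a group that is stable to hydride and hydroxide and slow to migrate, so that only O6 can lactonise in step 17.

Step 13
Reactants: 19 S-[(5E,8R)-6-methyl-8-{(2S,3S)-4-methylidene-5-oxo-2-[(tosyloxy)methyl]oxolan-3-yl}-8-(triisopropylsilyloxy)oct-5-en-2-yl] ethanethioate
Product: 20 (2S,3S,4R,6E)-2-hydroxy-3-(3-hydroxyprop-1-en-2-yl)-6-methyl-10-sulfanyl-4-(triisopropylsilyloxy)undec-6-en-1-yl 4-methylbenzenesulfonate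
Conditions: DIBAL-H (6 equiv), CH2Cl2, −78 to 0 °C; Rochelle salt work-up; used directly
Reagents that add atoms: none
Why: DIBAL-H reduces the lactone to the 2-methylene-1,4-diol and cleaves the thioester to the thiol, which removes both the acyloxy leaving group β to C5 and the Michael acceptor before the sulfur chemistry, while the primary sulfonate should survive at low temperature.

Step 14
Reactants: 20 (2S,3S,4R,6E)-2-hydroxy-3-(3-hydroxyprop-1-en-2-yl)-6-methyl-10-sulfanyl-4-(triisopropylsilyloxy)undec-6-en-1-yl 4-methylbenzenesulfonate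
Product: 21 (3S,4S,5R,7E)-4-(3-hydroxyprop-1-en-2-yl)-7,11-dimethyl-5-(triisopropylsilyloxy)thiacycloundec-7-en-3-ol
Conditions: Cs2CO3, degassed DMF, slow addition to 1 mM, 45 °C
Reagents that add atoms: none
Why: High-dilution SN2 of the caesium thiolate on the primary C5 sulfonate (or on the terminal epoxide formed from it, opened at C5) should close the eleven-membered thiacycle and leave C6 unchanged.

Step 15
Reactants: 21 (3S,4S,5R,7E)-4-(3-hydroxyprop-1-en-2-yl)-7,11-dimethyl-5-(triisopropylsilyloxy)thiacycloundec-7-en-3-ol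
Product: 22 (3S,4S,5R,7E)-3-hydroxy-4-(3-hydroxyprop-1-en-2-yl)-7,11-dimethyl-5-(triisopropylsilyloxy)thiacycloundec-7-ene 1,1-dioxide
Conditions: Oxone, NaHCO3, MeOH/THF/H2O, 0 °C to rt
Reagents that add atoms: potassium peroxymonosulfate (Oxone) [K+].OOS([O-])(=O)=O
Why: Peroxymonosulfate oxidises the sulfide via the sulfoxide to the sulfone and, without a ketone catalyst, should not epoxidise the olefins.

Step 16
Reactants: 22 (3S,4S,5R,7E)-3-hydroxy-4-(3-hydroxyprop-1-en-2-yl)-7,11-dimethyl-5-(triisopropylsilyloxy)thiacycloundec-7-ene 1,1-dioxide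
Product: 25 8β-(triisopropylsilyloxy)germacra-1(10)E,4E,11(13)-triene-6α,12-diol, via bromosulfone 23 (not isolated), via episulfone 24 (not isolated)
Conditions: CBr2F2, KOH/Al2O3, t-BuOH/CH2Cl2, 0 °C to rt
Reagents that add atoms: none
Why: Halogenative Ramberg–Bäcklund reaction: the sulfone is brominated at C5 by CBr2F2, the α′-carbanion at C4 displaces bromide in a 1,3-elimination (3-exo-tet; should the C6 alkoxide first close onto C5, the same carbanion opens the resulting α,β-epoxy sulfone at C5, the epoxy variant of the reaction) and so forges the C4–C5 bond as a thiirane 1,1-dioxide, which loses SO2 cheletropically to leave the C4=C5 olefin. The closest known reaction type is the Ramberg–Bäcklund ring contraction of macrocyclic sulfones to medium-ring cycloalkenes. Bond formation closes the three-membered episulfone and, because C4 and C5 were linked only through sulfur, turns the eleven-membered thiacycle into the ten-membered carbocycle. No stereocentre is created: C4 becomes sp2, so both C4 epimers of 22 converge on 25, and C6, C7 and C8 are not touched. The step needs E geometry at C4=C5 and must avoid β-elimination of the C6 oxygen from the C5 carbanion; the free C6 hydroxyl is present as its alkoxide, which is no leaving group, and the acidic C5–H of the episulfone allows equilibration under the strongly basic conditions to the isomer with C3 and C6 trans, which avoids a cis-fused bicyclo[8.1.0] system next to the E C1=C10 olefin, before SO2 is lost.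

Step 17
Reactants: 25 8β-(triisopropylsilyloxy)germacra-1(10)E,4E,11(13)-triene-6α,12-diol
Product: 27 8β-(triisopropylsilyloxy)germacra-1(10)E,4E,11(13)-trien-12,6α-olide, via lactol 26 (not isolated)
Conditions: TEMPO (0.2 equiv), PhI(OAc)2 (2.5 equiv), NaHCO3, CH2Cl2, rt
Reagents that add atoms: none
Why: TEMPO/PhI(OAc)2 oxidises only the primary allylic alcohol, the C6 hydroxyl adds to the aldehyde and the lactol is oxidised on to the trans-fused α-methylene lactone, O8 being silylated.

Step 18
Reactants: 27 8β-(triisopropylsilyloxy)germacra-1(10)E,4E,11(13)-trien-12,6α-olide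
Product: 28 8β-hydroxygermacra-1(10)E,4E,11(13)-trien-12,6α-olide (eupatolide)
Conditions: TBAF, AcOH, THF, 0 °C to rt
Reagents that add atoms: none
Why: Acetic acid-buffered fluoride removes the silyl ether without acid (which would trigger transannular cyclisation of the 1(10),4-diene) and without alkoxide-induced relactonisation to O8.

Step 19
Reactants: 28 8β-hydroxygermacra-1(10)E,4E,11(13)-trien-12,6α-olide
Product: 29 8β-tigloyloxygermacra-1(10)E,4E,11(13)-trien-12,6α-olide
Conditions: tiglic acid, DCC, DMAP (cat.), CH2Cl2, 0 °C to rt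
Reagents that add atoms: tiglic acid C/C=C(\C)C(O)=O
Why: Steglich esterification acylates the C8 hydroxyl with retention and keeps the E geometry of the tiglate.

Step 20
Reactants: 29 8β-tigloyloxygermacra-1(10)E,4E,11(13)-trien-12,6α-olide
Product: 30 1β,10α:4α,5β-diepoxy-8β-tigloyloxygermacr-11(13)-en-12,6α-olide (target)
Conditions: m-CPBA (2.4 equiv), NaHCO3, CH2Cl2, 0 °C to rt
Reagents that add atoms: m-chloroperoxybenzoic acid OOC(=O)c1cccc(Cl)c1
Why: Prilezhaev epoxidation attacks only the two electron-rich trisubstituted ring olefins, each from its exposed outer face in the crown conformation with C14 and C15 syn, which should give the 1β,10α- and 4α,5β-oxiranes (C1, C4, C5 and C10 all R).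

Compound list
1 | tert-butyl(but-3-yn-1-yloxy)dimethylsilane | C#CCCO[Si](C)(C)C(C)(C)C | starting material
2 | [(1E)-4-(tert-butyldimethylsilyloxy)-2-methylbut-1-enyl]dimethylalane | C/C(CCO[Si](C)(C)C(C)(C)C)=C\[Al](C)C | intermediate (not isolated)
3 | tert-butyl{[(3E)-4-iodo-3-methylbut-3-en-1-yl]oxy}dimethylsilane | C/C(CCO[Si](C)(C)C(C)(C)C)=C\I | intermediate
4 | (±)-but-3-en-2-ol | C=CC(C)O | starting material
5 | 9-(3-hydroxybutyl)-9-borabicyclo[3.3.1]nonane (hydroxyl held as its borinate) | CC(O)CCB1C2CCCC1CCC2 | intermediate (not isolated)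
6 | (±)-(5E)-8-(tert-butyldimethylsilyloxy)-6-methyloct-5-en-2-ol | CC(O)CC/C=C(\C)CCO[Si](C)(C)C(C)(C)C | intermediate
7 | (±)-S-[(5E)-8-(tert-butyldimethylsilyloxy)-6-methyloct-5-en-2-yl] ethanethioate | CC(=O)SC(C)CC/C=C(\C)CCO[Si](C)(C)C(C)(C)C | intermediate
8 | (±)-S-[(5E)-8-hydroxy-6-methyloct-5-en-2-yl] ethanethioate | CC(=O)SC(C)CC/C=C(\C)CCO | intermediate
9 | (±)-S-[(5E)-6-methyl-8-oxooct-5-en-2-yl] ethanethioate | CC(=O)SC(C)CC/C=C(\C)CC=O | intermediate
10 | (4R)-2,2-dimethyl-1,3-dioxolane-4-carbaldehyde ((R)-glyceraldehyde acetonide) | O=C[C@H]1COC(C)(C)O1 | starting material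
11 | methyl acrylate | C=CC(=O)OC | starting material
12 | methyl 2-{[(4R)-2,2-dimethyl-1,3-dioxolan-4-yl](hydroxy)methyl}prop-2-enoate (both carbinol epimers) | C=C(C(=O)OC)C(O)[C@H]1COC(C)(C)O1 | intermediate
13 | (5R)-4-hydroxy-5-(hydroxymethyl)-3-methylideneoxolan-2-one (both C4 epimers) | C=C1C(=O)O[C@H](CO)C1O | intermediate
14 | [(2R)-3-hydroxy-4-methylidene-5-oxooxolan-2-yl]methyl 4-methylbenzenesulfonate (both C3 epimers) | C=C1C(=O)O[C@H](COS(=O)(=O)c2ccc(C)cc2)C1O | intermediate
15 | [(2S)-4-(bromomethyl)-5-oxo-2,5-dihydrofuran-2-yl]methyl 4-methylbenzenesulfonate | O=C1O[C@H](COS(=O)(=O)c2ccc(C)cc2)C=C1CBr | intermediate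
16 | S-[(5E,8S)-8-hydroxy-6-methyl-8-{(2S,3R)-4-methylidene-5-oxo-2-[(tosyloxy)methyl]oxolan-3-yl}oct-5-en-2-yl] ethanethioate (germacrane 6S,7R,8S) | C=C1C(=O)O[C@H](COS(=O)(=O)c2ccc(C)cc2)[C@H]1[C@@H](O)C/C(C)=C/CCC(C)SC(C)=O | intermediate
17 | 8R formate ester of 18 (germacrane 6S,7R,8R) | C=C1C(=O)O[C@H](COS(=O)(=O)c2ccc(C)cc2)[C@H]1[C@H](OC=O)C/C(C)=C/CCC(C)SC(C)=O | intermediate (not isolated)
18 | S-[(5E,8R)-8-hydroxy-6-methyl-8-{(2S,3R)-4-methylidene-5-oxo-2-[(tosyloxy)methyl]oxolan-3-yl}oct-5-en-2-yl] ethanethioate (germacrane 6S,7R,8R) | C=C1C(=O)O[C@H](COS(=O)(=O)c2ccc(C)cc2)[C@H]1[C@H](O)C/C(C)=C/CCC(C)SC(C)=O | intermediate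
19 | S-[(5E,8R)-6-methyl-8-{(2S,3S)-4-methylidene-5-oxo-2-[(tosyloxy)methyl]oxolan-3-yl}-8-(triisopropylsilyloxy)oct-5-en-2-yl] ethanethioate (germacrane 6S,7S,8R) | C=C1C(=O)O[C@H](COS(=O)(=O)c2ccc(C)cc2)[C@H]1[C@H](O[Si](C(C)C)(C(C)C)C(C)C)C/C(C)=C/CCC(C)SC(C)=O | intermediate
20 | (2S,3S,4R,6E)-2-hydroxy-3-(3-hydroxyprop-1-en-2-yl)-6-methyl-10-sulfanyl-4-(triisopropylsilyloxy)undec-6-en-1-yl 4-methylbenzenesulfonate | C=C(CO)[C@@H]([C@H](O)COS(=O)(=O)c1ccc(C)cc1)[C@H](O[Si](C(C)C)(C(C)C)C(C)C)C/C(C)=C/CCC(C)S | intermediate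
21 | (3S,4S,5R,7E)-4-(3-hydroxyprop-1-en-2-yl)-7,11-dimethyl-5-(triisopropylsilyloxy)thiacycloundec-7-en-3-ol (C11 epimers) | C=C(CO)[C@@H]1[C@H](O[Si](C(C)C)(C(C)C)C(C)C)C/C(C)=C/CCC(C)SC[C@H]1O | intermediate
22 | (3S,4S,5R,7E)-3-hydroxy-4-(3-hydroxyprop-1-en-2-yl)-7,11-dimethyl-5-(triisopropylsilyloxy)thiacycloundec-7-ene 1,1-dioxide (C11 epimers) | C=C(CO)[C@@H]1[C@H](O[Si](C(C)C)(C(C)C)C(C)C)C/C(C)=C/CCC(C)S(=O)(=O)C[C@H]1O | intermediate
23 | 2-bromo derivative of sulfone 22 (bromine on germacrane C5, epimers) | C=C(CO)[C@@H]1[C@H](O[Si](C(C)C)(C(C)C)C(C)C)C/C(C)=C/CCC(C)S(=O)(=O)C(Br)[C@H]1O | intermediate (not isolated)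
24 | 4,5-episulfone: thiirane 1,1-dioxide spanning C4–C5 of the (1(10)E)-germacrene ring, 6α-oxido, 8β-OTIPS (C4/C5 configuration not defined) | C=C(CO)[C@@H]1[C@H](O[Si](C(C)C)(C(C)C)C(C)C)C/C(C)=C/CCC2(C)S(=O)(=O)C2[C@H]1O | intermediate (not isolated)
25 | 8β-(triisopropylsilyloxy)germacra-1(10)E,4E,11(13)-triene-6α,12-diol (6R,7S,8R) | C=C(CO)[C@@H]1[C@H](O[Si](C(C)C)(C(C)C)C(C)C)C/C(C)=C/CC/C(C)=C/[C@H]1O | intermediate
26 | 12-hydroxy-12,6α-epoxy-8β-(triisopropylsilyloxy)germacra-1(10)E,4E,11(13)-triene (lactol, C12 epimers) | C=C1C(O)O[C@H]2[C@H]1[C@H](O[Si](C(C)C)(C(C)C)C(C)C)C/C(C)=C/CC/C(C)=C/2 | intermediate (not isolated)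
27 | 8β-(triisopropylsilyloxy)germacra-1(10)E,4E,11(13)-trien-12,6α-olide (6R,7S,8R) | C=C1C(=O)O[C@H]2[C@H]1[C@H](O[Si](C(C)C)(C(C)C)C(C)C)C/C(C)=C/CC/C(C)=C/2 | intermediate
28 | 8β-hydroxygermacra-1(10)E,4E,11(13)-trien-12,6α-olide (eupatolide; 6R,7R,8R) | C=C1C(=O)O[C@H]2[C@H]1[C@H](O)C/C(C)=C/CC/C(C)=C/2 | intermediate
29 | 8β-tigloyloxygermacra-1(10)E,4E,11(13)-trien-12,6α-olide (6R,7R,8R) | C=C1C(=O)O[C@H]2[C@H]1[C@H](OC(=O)/C(C)=C/C)C/C(C)=C/CC/C(C)=C/2 | intermediate
30 | 1β,10α:4α,5β-diepoxy-8β-tigloyloxygermacr-11(13)-en-12,6α-olide (1R,4R,5R,6S,7R,8R,10R) | C=C1C(=O)O[C@H]2[C@H]1[C@H](OC(=O)/C(C)=C/C)C[C@@]1(C)O[C@@H]1CC[C@@]1(C)O[C@H]21 | target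

Total step count: 20. Longest linear sequence: 16 steps (steps 1–5, then 10–20).

Steps most likely to fail

Step 16. The carbanion chemistry may run off course in three ways: repeated bromination at C5 before ring closure, cleavage at the C5–C6 bond, and extrusion from the cis-fused episulfone, which would deliver the 4Z olefin. The fallback sets out from 22 and returns at 25, and takes the halogenation out of the ring-contraction step. The trianion of 22 (LiHMDS, THF, −78 °C) is chlorinated at C5 with hexachloroethane and, on warming to 0 °C, the C6 alkoxide closes onto C5 to give the α,β-epoxy sulfone F1, which is isolated. F1 is then submitted to the epoxy-Ramberg–Bäcklund reaction (LiOt-Bu, THF/t-BuOH, rt), in which the C4 carbanion opens the oxirane at C5 with no electrophilic halogen present, and should give 25.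

Step 14. Intermolecular S-alkylation to dimers and oligomers may outrun closure of the eleven-membered ring. The fallback sets out from 20 and returns at 21: sulfur is first put on C5 intermolecularly, the ring is closed through a reversible S–S bond, and one sulfur is then excised. Treatment of 20 with KSAc (DMF, rt, 0.2 M) should give the thioacetate thiol F2. Methanolysis (K2CO3, MeOH) and iodine titration at high dilution should give the twelve-membered cyclic disulfide F3, with disulfide exchange correcting oligomers. P(NEt2)3 (benzene, 50 °C) then removes one sulfur, the C4 thiolate displacing the thiophosphonium group from primary C5, to give 21.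

Step 10. Under the aqueous zinc conditions the β,γ-olefin of 9 may migrate into conjugation and the simple diastereoselection at C8 may erode. The fallback sets out from 15 and returns at 16, with allylboration in place of the Barbier reaction. Palladium-catalysed borylation of 15 (B2pin2, Pd2(dba)3, toluene, 50 °C) should give the allylboronate F4, which adds to freshly prepared 9 in toluene at rt without metal salt, acid or base through the same closed chair transition state; aqueous work-up then gives 16.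

Further compounds
F1 | step 16 | α,β-epoxy sulfone of 22 (oxirane spanning germacrane C5–C6, C6 configuration retained, C5 and C4 epimers) | C=C(CO)[C@@H]1[C@H](O[Si](C(C)C)(C(C)C)C(C)C)C/C(C)=C/CCC(C)S(=O)(=O)C2O[C@@H]12
F2 | step 14 | S-[(2S,3S,4R,6E)-2-hydroxy-3-(3-hydroxyprop-1-en-2-yl)-6-methyl-10-sulfanyl-4-(triisopropylsilyloxy)undec-6-en-1-yl] ethanethioate | C=C(CO)[C@@H]([C@H](O)CSC(C)=O)[C@H](O[Si](C(C)C)(C(C)C)C(C)C)C/C(C)=C/CCC(C)S
F3 | step 14 | (4S,5S,6R,8E)-5-(3-hydroxyprop-1-en-2-yl)-8,12-dimethyl-6-(triisopropylsilyloxy)-1,2-dithiacyclododec-8-en-4-ol (C12 epimers) | C=C(CO)[C@@H]1[C@H](O[Si](C(C)C)(C(C)C)C(C)C)C/C(C)=C/CCC(C)SSC[C@H]1O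
F4 | step 10 | [(2S)-5-oxo-4-[(4,4,5,5-tetramethyl-1,3,2-dioxaborolan-2-yl)methyl]-2,5-dihydrofuran-2-yl]methyl 4-methylbenzenesulfonate | O=C1O[C@H](COS(=O)(=O)c2ccc(C)cc2)C=C1CB3OC(C)(C)C(C)(C)O3
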